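**Plan**

1. Retrosynthesis: the C15 ketone and the C7 acetate are adjusted last. Cutting C12–C13 while re-forming C8–C9 (retro-oxy-Cope) contracts the ten-membered ring to a trans-decalin whose ring B is spiro-fused at C8 to a 4-methylidenecyclopentene (ring D). Ring D is cut to vinyl + propargyl on C8, C8–C9 (Claisen) opens ring B, and C10–C1 opens ring A.
2. Forward order: acyclic chloro ester → ring A (C10–C1) → ring B (C8–C9) → ring D on C8 → ring expansion (C12–C13 formed, C8–C9 cleaved) → C15=O.
3. Enabling feature: C10 is the α-carbon of the C9 carbonyl and C1 is a primary carbon tied to C5 through the gem-dimethyl carbon C4, so ring A (C1–C5, C10) can close by enolate alkylation while C9 is still outside any ring.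
4. Stereochemistry: C5 comes from a CBS reduction relayed by a Johnson–Claisen rearrangement; C10 follows from C5 (allylic strain, key step); C8 (transient) is set anti to the C20 methyl; C7 by axial hydride; C13 is relayed from C8 in the oxy-Cope step.

Key step: step 5

Remark: atoms carry kaurane locants (C1–C20; ring A = C1–C5 + C10, ring B = C5–C10, ring D = C8 + C13–C16); ethenyl(phenyl)iodonium tetrafluoroborate is taken as made beforehand from trimethyl(vinyl)silane.

**Route**

Step 1
Reactants: 1 isobutyl 5-chloro-2,2-dimethylpentanoate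
Product: 2 5-chloro-2,2-dimethylpentanal
Conditions: i-Bu2AlH (1.1 equiv), CH2Cl2, −78 °C; aq potassium sodium tartrate
Reagents that add atoms: none
Why: Partial hydride reduction of an α,α-disubstituted ester should stop at the aldehyde because the crowded aluminium hemiacetal survives at −78 °C until the quench.

Step 2
Reactants: 2 5-chloro-2,2-dimethylpentanal
Product: 3 (3E)-8-chloro-5,5-dimethyloct-3-en-2-one
Conditions: NaH, (MeO)2P(O)CH2COCH3, THF, 0 → 40 °C
Reagents that add atoms: dimethyl (2-oxopropyl)phosphonate, COP(=O)(CC(C)=O)OC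
Why: Horner–Wadsworth–Emmons olefination of a non-enolizable aldehyde with a stabilized keto-phosphonate anion should give the (E)-enone.

Step 3
Reactants: 3 (3E)-8-chloro-5,5-dimethyloct-3-en-2-one
Product: 4 (2R,3E)-8-chloro-5,5-dimethyloct-3-en-2-ol
Conditions: (S)-2-methyl-CBS-oxazaborolidine (10 mol %), catecholborane, toluene, −78 °C
Reagents that add atoms: none
Why: Corey–Bakshi–Shibata reduction, in which the (S)-oxazaborolidine tells the methyl from the alkenyl group and directs 1,2-hydride delivery to give the (R)-allylic alcohol.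

Step 4
Reactants: 4 (2R,3E)-8-chloro-5,5-dimethyloct-3-en-2-ol
Product: 6 ethyl (3S,4E)-3-(5-chloro-2-methylpentan-2-yl)-2-methylhex-4-enoate, via ketene acetal 5 (not isolated)
Conditions: EtC(OEt)3, EtCO2H (cat.), xylene, 140 °C, ethanol distilled off
Reagents that add atoms: triethyl orthopropionate, CCC(OCC)(OCC)OCC
Why: Johnson–Claisen rearrangement through a chair with the carbinol methyl equatorial should transfer the (R)-carbinol configuration to C5 (3S) and give the (E)-propenyl group; the configuration at C2 (the later C10) is immaterial because it is erased in step 5.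

Step 5
Reactants: 6 ethyl (3S,4E)-3-(5-chloro-2-methylpentan-2-yl)-2-methylhex-4-enoate
Product: 8 ethyl (1R,2R)-1,3,3-trimethyl-2-[(1E)-prop-1-en-1-yl]cyclohexane-1-carboxylate, via lithium enolate 7 (not isolated)
Conditions: LDA, NaI (10 mol %), THF–DMPU, −78 → 25 °C
Reagents that add atoms: none
Why: LDA removes the only acidic hydrogen (C10–H, α to the ester) and the enolate carbon C10 displaces the primary chloride at C1 in an intramolecular SN2 reaction. The closest known reaction type is the cycloalkylation of an ester enolate by an ω-haloalkyl chain. Ring A (C1–C2–C3–C4–C5–C10) closes in the 6-(enolexo)-exo-tet mode through a chair in which the gem-dimethyl carbon C4 is part of the tether. The new quaternary stereocenter C10 is controlled by C5 through allylic 1,3-strain: C5–H lies in the enolate plane, the tether and the propenyl group sit on opposite faces, so C1 bonds anti to the propenyl group, the ester ends trans to it and the methyl group is axial. The step needs C- over O-alkylation and this trans relation; the six-membered SN2 geometry should secure the first and the exocyclic position of the enolate the second, whereas an enolate held inside a preformed ring B would be expected to close cis.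

Step 6
Reactants: 8 ethyl (1R,2R)-1,3,3-trimethyl-2-[(1E)-prop-1-en-1-yl]cyclohexane-1-carboxylate
Product: 9 ethyl (1R,2R)-1,3,3-trimethyl-2-(2-oxopropyl)cyclohexane-1-carboxylate
Conditions: Pd(OAc)2 (5 mol %), 1,4-benzoquinone, aq HBF4, DMA–MeCN–H2O, 25 °C
Reagents that add atoms: water, O
Why: Tsuji–Wacker oxidation of the internal alkene, in which hydroxypalladation should place oxygen on the methyl-bearing carbon C7, remote from the neopentyl-like C5, and so give the methyl ketone.

Step 7
Reactants: 9 ethyl (1R,2R)-1,3,3-trimethyl-2-(2-oxopropyl)cyclohexane-1-carboxylate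
Product: 10 (4aR,8aR)-5,5,8a-trimethylhexahydronaphthalene-1,3(2H,4H)-dione
Conditions: KOt-Bu (2.2 equiv), THF, 65 °C; aq HCl
Reagents that add atoms: none
Why: Intramolecular Claisen (Dieckmann-type) condensation: the methyl ketone enolate carbon C8 acylates the ester carbonyl C9 in a 6-exo-trig closure driven by deprotonation of the 1,3-dione, and C5 and C10 cannot enolize, so the trans fusion is kept.

Step 8
Reactants: 10 (4aR,8aR)-5,5,8a-trimethylhexahydronaphthalene-1,3(2H,4H)-dione
Product: 11 (4aR,8aR)-5,5,8a-trimethyl-2-(prop-2-yn-1-yl)hexahydronaphthalene-1,3(2H,4H)-dione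
Conditions: propargyl bromide (1.05 equiv), KOH, H2O, 50 °C
Reagents that add atoms: propargyl bromide, C#CCBr
Why: C-alkylation of a cyclic 1,3-dione enolate at C8 with a propargylic halide, for which aqueous hydroxide favours carbon over oxygen attack.

Step 9
Reactants: 11 (4aR,8aR)-5,5,8a-trimethyl-2-(prop-2-yn-1-yl)hexahydronaphthalene-1,3(2H,4H)-dione
Product: 12 (2S,4aR,8aR)-2-ethenyl-5,5,8a-trimethyl-2-(prop-2-yn-1-yl)hexahydronaphthalene-1,3(2H,4H)-dione
Conditions: KOt-Bu, THF, −78 °C; ethenyl(phenyl)iodonium tetrafluoroborate, −78 → 0 °C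
Reagents that add atoms: ethenyl(phenyl)iodonium tetrafluoroborate, C=C[I+]c1ccccc1.F[B-](F)(F)F
Why: α-Vinylation of a 2-substituted 1,3-dicarbonyl enolate by an alkenyl(aryl)iodonium salt (ligand coupling on iodine), in which the vinyl group should enter C8 from the face anti to the axial C20 methyl and leave the propargyl group syn to C20.

Step 10
Reactants: 12 (2S,4aR,8aR)-2-ethenyl-5,5,8a-trimethyl-2-(prop-2-yn-1-yl)hexahydronaphthalene-1,3(2H,4H)-dione
Product: 14 (1S,4a'R,8a'R)-5',5',8a'-trimethyl-4-methylidene-4a',5',6',7',8',8a'-hexahydro-1'H-spiro[cyclopent-2-ene-1,2'-naphthalene]-1',3'(4'H)-dione, via triene 13 (not isolated)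
Conditions: second-generation Grubbs catalyst (5 mol %), ethylene (1 atm), toluene, 80 °C; then Ar purge, 80 °C
Reagents that add atoms: ethylene, C=C
Why: Enyne cross-metathesis of the terminal alkyne with ethylene should give the 2-substituted butadiene, whose vinyl arm then closes onto the C8 vinyl group by ring-closing metathesis to the five-membered ring D without touching the C8 stereocenter.

Step 11
Reactants: 14 (1S,4a'R,8a'R)-5',5',8a'-trimethyl-4-methylidene-4a',5',6',7',8',8a'-hexahydro-1'H-spiro[cyclopent-2-ene-1,2'-naphthalene]-1',3'(4'H)-dione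
Product: 15 (1S,3'R,4a'R,8a'R)-3'-hydroxy-5',5',8a'-trimethyl-4-methylidene-octahydro-1'H-spiro[cyclopent-2-ene-1,2'-naphthalen]-1'-one
Conditions: NaBH4, MeOH–CH2Cl2, −40 °C
Reagents that add atoms: none
Why: Chemoselective borohydride reduction: C9 is flanked by two quaternary carbons, so only the C7 ketone should react, and axial hydride delivery should give the equatorial alcohol (7R).

Step 12
Reactants: 15 (1S,3'R,4a'R,8a'R)-3'-hydroxy-5',5',8a'-trimethyl-4-methylidene-octahydro-1'H-spiro[cyclopent-2-ene-1,2'-naphthalen]-1'-one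
Product: 16 (1S,3'R,4a'R,8a'R)-3'-[(tert-butyldimethylsilyl)oxy]-5',5',8a'-trimethyl-4-methylidene-octahydro-1'H-spiro[cyclopent-2-ene-1,2'-naphthalen]-1'-one
Conditions: TBSOTf, 2,6-lutidine, CH2Cl2, 0 °C
Reagents that add atoms: tert-butyldimethylsilyl trifluoromethanesulfonate, CC(C)(C)[Si](C)(C)OS(=O)(=O)C(F)(F)F
Why: Silyl ether formation with the silyl triflate, which is reactive enough for a secondary alcohol next to a quaternary carbon.

Step 13
Reactants: 16 (1S,3'R,4a'R,8a'R)-3'-[(tert-butyldimethylsilyl)oxy]-5',5',8a'-trimethyl-4-methylidene-octahydro-1'H-spiro[cyclopent-2-ene-1,2'-naphthalen]-1'-one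
Product: 17 (1S,1'S,3'R,4a'R,8a'R)-3'-[(tert-butyldimethylsilyl)oxy]-1'-ethenyl-5',5',8a'-trimethyl-4-methylidene-octahydro-1'H-spiro[cyclopent-2-ene-1,2'-naphthalen]-1'-ol
Conditions: CH2=CHMgBr, CeCl3, THF, −78 → 0 °C; aq NH4Cl
Reagents that add atoms: vinylmagnesium bromide, C=C[Mg]Br
Why: 1,2-Addition of a vinylcerium reagent to the non-enolizable C9 ketone, which should occur on the face anti to the C20 methyl and to the axial C15 methylene and so give the axial vinyl group (9S).

Step 14
Reactants: 17 (1S,1'S,3'R,4a'R,8a'R)-3'-[(tert-butyldimethylsilyl)oxy]-1'-ethenyl-5',5',8a'-trimethyl-4-methylidene-octahydro-1'H-spiro[cyclopent-2-ene-1,2'-naphthalen]-1'-ol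
Product: 21 (1S,1'R,3'R,4a'R,8a'R)-3'-[(tert-butyldimethylsilyl)oxy]-1'-ethenyl-5',5',8a'-trimethyl-4-methylidene-octahydro-1'H-spiro[cyclopent-2-ene-1,2'-naphthalen]-1'-ol, via sulfenate 18 (not isolated), via allylic sulfoxide 19 (not isolated), via epimeric sulfenate 20 (not isolated)
Conditions: n-BuLi, THF, −78 °C; PhSCl (1.0 equiv), −78 → 25 °C; then P(OMe)3, MeOH, 60 °C
Reagents that add atoms: none
Why: Mislow–Evans [2,3]-sigmatropic shuttle: the sulfenate rearranges to the allylic sulfoxide (C9=C11), which should re-close on the open face of C9 (anti to C20 and C15) before the thiophile cleaves the S–O bond, so the carbinol is epimerized to the isomer with equatorial vinyl and axial oxygen.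

Step 15
Reactants: 21 (1S,1'R,3'R,4a'R,8a'R)-3'-[(tert-butyldimethylsilyl)oxy]-1'-ethenyl-5',5',8a'-trimethyl-4-methylidene-octahydro-1'H-spiro[cyclopent-2-ene-1,2'-naphthalen]-1'-ol
Product: 24 (5R,7R,10R,13S)-7-[(tert-butyldimethylsilyl)oxy]-8,9-secokaura-8(14),16-dien-9-one, via potassium alkoxide 22 (not isolated), via potassium enolate 23 (not isolated)
Conditions: KH, 18-crown-6, THF, 0 → 50 °C; aq NH4Cl
Reagents that add atoms: none
Why: Anionic oxy-Cope rearrangement: the C9 vinyl group and C14 on C8 are trans-diequatorial, so a chair transition state should form C12–C13 and cleave C8–C9 to expand ring B to the ten-membered ring, while the spiro ring forces C12 onto the C9 face of the cyclopentene (setting C13 as S) and keeps C15 cis to C13, so that C8=C14 is E within the large ring.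

Step 16
Reactants: 24 (5R,7R,10R,13S)-7-[(tert-butyldimethylsilyl)oxy]-8,9-secokaura-8(14),16-dien-9-one
Product: 25 (5R,7R,10R,13S)-7-hydroxy-8,9-secokaura-8(14),16-dien-9-one
Conditions: HF·pyridine, pyridine, THF, 0 → 25 °C
Reagents that add atoms: none
Why: Fluoride-driven cleavage of the silyl ether (Si–F bond formation) under buffered conditions that should leave the skipped diene and the ketone alone.

Step 17
Reactants: 25 (5R,7R,10R,13S)-7-hydroxy-8,9-secokaura-8(14),16-dien-9-one
Product: 26 (5R,7R,10R,13S)-9-oxo-8,9-secokaura-8(14),16-dien-7-yl acetate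
Conditions: Ac2O, DMAP, pyridine, CH2Cl2, 25 °C
Reagents that add atoms: acetic anhydride, CC(=O)OC(C)=O
Why: Acetylation of the only hydroxyl group by nucleophilic (DMAP) acyl-transfer catalysis.

Step 18
Reactants: 26 (5R,7R,10R,13S)-9-oxo-8,9-secokaura-8(14),16-dien-7-yl acetate
Product: 27 (5R,7R,10R,13S)-15-hydroxy-9-oxo-8,9-secokaura-8(14),16-dien-7-yl acetate
Conditions: SeO2 (0.5 equiv), t-BuOOH, CH2Cl2, 0 → 25 °C
Reagents that add atoms: selenium dioxide, O=[Se]=O; tert-butyl hydroperoxide (stoichiometric oxygen source), CC(C)(C)OO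
Why: Selenium dioxide allylic oxidation (ene reaction then [2,3]-shift) at the exocyclic C16=C17, where hydrogen should be taken from the doubly allylic methylene C15 in preference to the methine C13, as in the usual 15-hydroxylation of kaur-16-enes; the C15 configuration is irrelevant.

Step 19
Reactants: 27 (5R,7R,10R,13S)-15-hydroxy-9-oxo-8,9-secokaura-8(14),16-dien-7-yl acetate
Product: 28 (5R,7R,10R,13S)-9,15-dioxo-8,9-secokaura-8(14),16-dien-7-yl acetate
Conditions: Dess–Martin periodinane, CH2Cl2, 0 → 25 °C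
Reagents that add atoms: none
Why: Dess–Martin oxidation of the doubly allylic alcohol to the cross-conjugated dienone under non-basic conditions that should spare the allylic acetate.

**Compound list**

1 | isobutyl 5-chloro-2,2-dimethylpentanoate | CC(C)COC(=O)C(C)(C)CCCCl | starting material
2 | 5-chloro-2,2-dimethylpentanal | O=CC(C)(C)CCCCl | intermediate
3 | (3E)-8-chloro-5,5-dimethyloct-3-en-2-one | CC(=O)/C=C/C(C)(C)CCCCl | intermediate
4 | (2R,3E)-8-chloro-5,5-dimethyloct-3-en-2-ol | C[C@@H](O)/C=C/C(C)(C)CCCCl | intermediate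
5 | ketene acetal 1-ethoxy-1-{[(2R,3E)-8-chloro-5,5-dimethyloct-3-en-2-yl]oxy}prop-1-ene (not isolated) | CC=C(OCC)O[C@H](C)/C=C/C(C)(C)CCCCl | intermediate
6 | ethyl (3S,4E)-3-(5-chloro-2-methylpentan-2-yl)-2-methylhex-4-enoate (both C2 epimers) | CCOC(=O)C(C)[C@H](/C=C/C)C(C)(C)CCCCl | intermediate
7 | lithium enolate of 6 (not isolated) | CCOC([O-])=C(C)[C@H](/C=C/C)C(C)(C)CCCCl.[Li+] | intermediate
8 | ethyl (1R,2R)-1,3,3-trimethyl-2-[(1E)-prop-1-en-1-yl]cyclohexane-1-carboxylate (ester and propenyl trans) | CCOC(=O)[C@]1(C)CCCC(C)(C)[C@H]1/C=C/C | intermediate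
9 | ethyl (1R,2R)-1,3,3-trimethyl-2-(2-oxopropyl)cyclohexane-1-carboxylate | CCOC(=O)[C@]1(C)CCCC(C)(C)[C@H]1CC(C)=O | intermediate
10 | (4aR,8aR)-5,5,8a-trimethylhexahydronaphthalene-1,3(2H,4H)-dione (trans-fused) | O=C1CC(=O)[C@]2(C)CCCC(C)(C)[C@H]2C1 | intermediate
11 | (4aR,8aR)-5,5,8a-trimethyl-2-(prop-2-yn-1-yl)hexahydronaphthalene-1,3(2H,4H)-dione (C2 epimers and enol forms) | O=C1C(CC#C)C(=O)[C@]2(C)CCCC(C)(C)[C@H]2C1 | intermediate
12 | (2S,4aR,8aR)-2-ethenyl-5,5,8a-trimethyl-2-(prop-2-yn-1-yl)hexahydronaphthalene-1,3(2H,4H)-dione (vinyl anti, propargyl syn to the 8a-methyl) | O=C1[C@](CC#C)(C=C)C(=O)[C@]2(C)CCCC(C)(C)[C@H]2C1 | intermediate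
13 | (2S,4aR,8aR)-2-ethenyl-5,5,8a-trimethyl-2-(2-methylidenebut-3-en-1-yl)hexahydronaphthalene-1,3(2H,4H)-dione (not isolated) | O=C1[C@](CC(=C)C=C)(C=C)C(=O)[C@]2(C)CCCC(C)(C)[C@H]2C1 | intermediate
14 | (1S,4a'R,8a'R)-5',5',8a'-trimethyl-4-methylidene-4a',5',6',7',8',8a'-hexahydro-1'H-spiro[cyclopent-2-ene-1,2'-naphthalene]-1',3'(4'H)-dione (ring CH2 of the cyclopentene syn to the 8a'-methyl) | O=C1[C@@]2(CC(=C)C=C2)C(=O)[C@]3(C)CCCC(C)(C)[C@H]3C1 | intermediate
15 | (1S,3'R,4a'R,8a'R)-3'-hydroxy-5',5',8a'-trimethyl-4-methylidene-octahydro-1'H-spiro[cyclopent-2-ene-1,2'-naphthalen]-1'-one (equatorial OH) | O[C@H]1[C@@]2(CC(=C)C=C2)C(=O)[C@]3(C)CCCC(C)(C)[C@H]3C1 | intermediate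
16 | tert-butyldimethylsilyl ether of 15 | CC(C)(C)[Si](C)(C)O[C@H]1[C@@]2(CC(=C)C=C2)C(=O)[C@]3(C)CCCC(C)(C)[C@H]3C1 | intermediate
17 | (1S,1'S,3'R,4a'R,8a'R)-3'-[(tert-butyldimethylsilyl)oxy]-1'-ethenyl-5',5',8a'-trimethyl-4-methylidene-octahydro-1'H-spiro[cyclopent-2-ene-1,2'-naphthalen]-1'-ol (vinyl axial, anti to the 8a'-methyl) | CC(C)(C)[Si](C)(C)O[C@H]1[C@@]2(CC(=C)C=C2)[C@](O)(C=C)[C@]3(C)CCCC(C)(C)[C@H]3C1 | intermediate
18 | O-phenylsulfanyl derivative (sulfenate) of 17 (not isolated) | CC(C)(C)[Si](C)(C)O[C@H]1[C@@]2(CC(=C)C=C2)[C@](OSc4ccccc4)(C=C)[C@]3(C)CCCC(C)(C)[C@H]3C1 | intermediate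
19 | 1'-[2-(phenylsulfinyl)ethylidene] allylic sulfoxide (not isolated; alkene geometry and sulfur configuration open) | CC(C)(C)[Si](C)(C)O[C@H]1[C@@]2(CC(=C)C=C2)C(=CCS(=O)c4ccccc4)[C@]3(C)CCCC(C)(C)[C@H]3C1 | intermediate
20 | 1'-epimeric sulfenate, O-phenylsulfanyl derivative of 21 (not isolated) | CC(C)(C)[Si](C)(C)O[C@H]1[C@@]2(CC(=C)C=C2)[C@@](OSc4ccccc4)(C=C)[C@]3(C)CCCC(C)(C)[C@H]3C1 | intermediate
21 | (1S,1'R,3'R,4a'R,8a'R)-3'-[(tert-butyldimethylsilyl)oxy]-1'-ethenyl-5',5',8a'-trimethyl-4-methylidene-octahydro-1'H-spiro[cyclopent-2-ene-1,2'-naphthalen]-1'-ol (vinyl equatorial, OH axial) | CC(C)(C)[Si](C)(C)O[C@H]1[C@@]2(CC(=C)C=C2)[C@@](O)(C=C)[C@]3(C)CCCC(C)(C)[C@H]3C1 | intermediate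
22 | potassium alkoxide of 21 (not isolated) | CC(C)(C)[Si](C)(C)O[C@H]1[C@@]2(CC(=C)C=C2)[C@@]([O-])(C=C)[C@]3(C)CCCC(C)(C)[C@H]3C1.[K+] | intermediate
23 | potassium C9(C11) enolate of 24 (not isolated) | C=C1CC2=C[C@@H]1CC=C([O-])[C@]1(C)CCCC(C)(C)[C@H]1C[C@H]2O[Si](C)(C)C(C)(C)C.[K+] | intermediate
24 | (5R,7R,10R,13S)-7-[(tert-butyldimethylsilyl)oxy]-8,9-secokaura-8(14),16-dien-9-one (ring A fused to a bicyclo[7.2.1]dodecadiene) | C=C1CC2=C[C@@H]1CCC(=O)[C@]1(C)CCCC(C)(C)[C@H]1C[C@H]2O[Si](C)(C)C(C)(C)C | intermediate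
25 | (5R,7R,10R,13S)-7-hydroxy-8,9-secokaura-8(14),16-dien-9-one | C=C1CC2=C[C@@H]1CCC(=O)[C@]1(C)CCCC(C)(C)[C@H]1C[C@H]2O | intermediate
26 | (5R,7R,10R,13S)-9-oxo-8,9-secokaura-8(14),16-dien-7-yl acetate | C=C1CC2=C[C@@H]1CCC(=O)[C@]1(C)CCCC(C)(C)[C@H]1C[C@H]2OC(C)=O | intermediate
27 | (5R,7R,10R,13S)-15-hydroxy-9-oxo-8,9-secokaura-8(14),16-dien-7-yl acetate (C15 epimers) | C=C1C(O)C2=C[C@@H]1CCC(=O)[C@]1(C)CCCC(C)(C)[C@H]1C[C@H]2OC(C)=O | intermediate
28 | (5R,7R,10R,13S)-9,15-dioxo-8,9-secokaura-8(14),16-dien-7-yl acetate | C=C1C(=O)C2=C[C@@H]1CCC(=O)[C@]1(C)CCCC(C)(C)[C@H]1C[C@H]2OC(C)=O | target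

**Totals**

Total step count: 19. Longest linear sequence: 19 steps (the route is fully linear from 1).

**Three steps most likely to fail**

Step 14. The sulfenyl chloride may add to the ring D diene instead of the alkoxide, or the sulfenate may be trapped on its original face, so that the carbinol is not epimerized and no chair geometry is available for the rearrangement. The fallback sets out from 17 and uses a neutral thermal oxy-Cope rearrangement instead of epimerization plus an anionic chair. The tertiary alcohol of 17 is silylated (TMSOTf, 2,6-lutidine) to the 1'-O-trimethylsilyl ether of 17 F1, which is heated in degassed o-dichlorobenzene with a trace of Et3N at 200–220 °C. Because the spiro ring keeps C15 cis to C13, the only [3,3] path open is a boat, which again joins C12 to C13 on the C9 face and should give the 9-O-trimethylsilyl enol ether of 24 F2. Methanolysis (K2CO3, MeOH) then brings the route back at 24, leaving out 21.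

Step 9. Ligand coupling at the crowded, fully substituted enolate carbon may be slower than O-vinylation or decay of the iodonium salt, and facial control may erode. The fallback sets out from 11 and replaces the iodonium salt by a vinyl cation equivalent. Conjugate addition of the dione enolate (NaH cat., THF–t-BuOH) to phenyl vinyl sulfoxide, again anti to C20, gives (2S,4aR,8aR)-5,5,8a-trimethyl-2-[2-(phenylsulfinyl)ethyl]-2-(prop-2-yn-1-yl)hexahydronaphthalene-1,3(2H,4H)-dione F3. Thermal syn-elimination of the sulfoxide (toluene, CaCO3, 110 °C) then returns the route at 12.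

Step 13. The vinyl metal may fail to add to a ketone flanked by two quaternary carbons, with recovery of ketone or reduction taking over. The fallback sets out from 16 and uses a slimmer nucleophile. Addition of ethynylmagnesium bromide with CeCl3 (or lithium acetylide–ethylenediamine) on the same face should give the 1'-ethynyl analogue of 17 F4. Hydroxyl-directed trans-hydroalumination of this propargylic alcohol (NaAlH2(OCH2CH2OMe)2, THF, then water) returns the route at 17.

Further compounds
F1 | step 14 | 1'-O-trimethylsilyl ether of 17 | CC(C)(C)[Si](C)(C)O[C@H]1[C@@]2(CC(=C)C=C2)[C@](O[Si](C)(C)C)(C=C)[C@]3(C)CCCC(C)(C)[C@H]3C1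
F2 | step 14 | 9-O-trimethylsilyl enol ether of 24 | C=C1CC2=C[C@@H]1CC=C(O[Si](C)(C)C)[C@]1(C)CCCC(C)(C)[C@H]1C[C@H]2O[Si](C)(C)C(C)(C)C
F3 | step 9 | (2S,4aR,8aR)-5,5,8a-trimethyl-2-[2-(phenylsulfinyl)ethyl]-2-(prop-2-yn-1-yl)hexahydronaphthalene-1,3(2H,4H)-dione | O=C1[C@](CC#C)(CCS(=O)c3ccccc3)C(=O)[C@]2(C)CCCC(C)(C)[C@H]2C1
F4 | step 13 | 1'-ethynyl analogue of 17 | CC(C)(C)[Si](C)(C)O[C@H]1[C@@]2(CC(=C)C=C2)[C@](O)(C#C)[C@]3(C)CCCC(C)(C)[C@H]3C1
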